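In a one-step world product would rise from the first second, but the earlier runs show a lag (induction period): the south run read 0% at 20.0 s and first stood clear of the scatter at 30.0 s.

| flask | starting material | reagent in the second phase | protic impurity | remark | time | volume of the second phase over the first |
|---|---|---|---|---|---|---|
| south-west | 0.20 M | 0.12 M | 0.10 M | run made earlier |  |  |
| north-west | 0.20 M | 0.18 M | 0.10 M | run made earlier |  |  |
| south | 0.30 M | 0.24 M | 0.10 M | run made earlier |  |  |
| flask | 0.20 M | 0.240 M | 0.100 M |  | 2.0 min | 0.25 |

- south-west (time / s: product / %): 10.0: 0; 25.0: 0; 40.0: 3; 60.0: 3; 90.0: 9; 120: 12
- north-west (time / s: product / %): 10.0: 0; 15.0: 2; 25.0: 1; 40.0: 4; 80.0: 8; 120: 18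
- south (time / s: product / %): 10.0: 0; 20.0: 0; 30.0: 5; 60.0: 7; 120: 21

(scatter of a reading: 1.5 percentage points)

- in the second phase: reagent in the second phase; everything else is in the first
- charges count per volume of the first phase; a concentration in a rate is the amount of a species over the volume of its own phase; every rate counts per litre of the first phase
- the analysis behind the earlier runs scatters by 1.5 percentage points, standard deviation
- steps that have been proposed: starting material + protic impurity -> quenched substrate; starting material + reagent in the reaction phase <-> product; reagent in the reaction phase <-> reagent in the second phase
- the earlier runs hold the two phases in the same ratio of volumes as the flask asked about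

- Friday's: doubling the amount of reagent in the second phase, all else as stated
- Monday's: doubling the transfer coefficient of the reagent in the second phase, all else as stated

- product at 2.0 min, in percent of the starting material charged
- the change that raises the amount of product at 2.0 min, in percent of the starting material charged most ("none" if none brings more than 2 percentage points) (Friday's / Monday's / none)
- amount of product at 2.0 min, in percent of the starting material charged, after Friday's

I first asked what the flask's figure depends on. Time needed no correction: the flask is read at 120 s, the time of the last south-west and north-west readings, so the lag is already inside them. The protic impurity stood at 0.10 M and 0.10 M in those runs, as in the flask, and the phase ratio and the starting material at 0.20 M match too. The reagent charge is what differs, so it has to be known well. I therefore took the reagent yield, the fraction of starting material found as product at the last reading per molar of reagent charged: 1.00 L mol⁻¹ from the north-west run, and 1.00 L mol⁻¹ from the south-west run. One scatter on the north-west reading moves the flask's figure by 2 percentage points. My figure for the flask was 24.0%. For Friday's change the same straight line gave 48.0%, though that charge lies outside the runs.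

The forecast, which read the lag as pointing to “slow transfer of reagent into the reaction phase”, gave 23%, chose Friday's and put that change at 40%, less than my straight line.

The flask gave 23.8%. Friday's brought more than Monday's, reaching 42.2%, a gain of 18 points against 11 points.

    starting material + protic impurity → quenched substrate (k = 0.0224 L mol⁻¹ s⁻¹)
    starting material + reagent in the reaction phase ⇌ product (K = 230 L mol⁻¹, k = 0.0653 L mol⁻¹ s⁻¹)
    reagent in the reaction phase ⇌ reagent in the second phase, rate k3*([reagent in the reaction phase] - [reagent in the second phase]/K3) per volume of the first phase (partition coefficient = 1.60, kL = 0.00223 s⁻¹)

In the flask at 2.00 min, reagent in the reaction phase had risen from 0.0142 M at 0.200 min to 0.0608 M, with 54.8% of its charge still in the second phase. By then product stood at 23.8%, quenched substrate at 17.4%, and 58.7% of the starting material remained. Read at 80 s, the same flask should stand, by the reagent yield scaled to the time past the lag, at 13.3%; the computed result is 14.3%.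

All runs are calculated on assumed constants; the scatter is artificial.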